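**Fixed budget.** In this flask the charge of coupling partner, 0.0450 M, is conserved across the partner itself, target, second product and decomposed reagent, so the target is the part of that charge that has reacted times the share that coupling takes.

starting material 0.050 M; coupling partner 0.900 equiv; second substrate 1.00 equiv; protic impurity 5.00 mM; time 5.0 d

    starting material + coupling partner → target (k1 = 0.014 M⁻¹ s⁻¹)
    second substrate + coupling partner → second product (k2 = 0.023 M⁻¹ s⁻¹)
    starting material + protic impurity → quenched substrate (k3 = 1.8 M⁻¹ s⁻¹)
    second substrate ⇌ dormant form (K4 = 4.4, k4 = 0.0010 s⁻¹)
    coupling partner → decomposed reagent (k5 = 2.2 × 10⁻⁴ s⁻¹)

- the state of affairs at 5.0 d: stopped, and by what, or still going (it is still moving / all of the starting material has reacted / forward and back rates have come level / the coupling partner has run out first)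
- how much of the starting material has reacted by 5.0 d
- how much target there is at 5.0 d, in percent of the starting material charged

**Frozen levels.** Coupling starts at 0.070 of the quench rate, so I took the protic impurity's 5.00 mM off the starting material at once and froze it at 0.0450 M. Free second substrate relaxes from its charge towards 0.00926 M, so I froze it midway, at 0.0296 M. On these levels the partner's half-life is 0.126 h, shorter than the relaxation half-life of 0.157 h but not by a factor of two, and the midpoint rests on that.

**Partner share.** The partner share, 0.411, is the pseudo-first-order rate of partner loss to target divided by that rate plus the losses to second product and decomposition. It gave me 37.0% target and, with the quench added, 47.0% conversion. Since the partner's half-life is far shorter than the run, I expected it to run out first, as limiting reagent.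

**One number?** Barely. Second substrate frozen at its charge gives 0.315, and frozen at its relaxed level 0.593. I also ignored the fall of starting material and the second substrate spent on coupling, which pull the share in opposite directions.

**The forecast.** It said the coupling partner has run out first, with 48.6% conversion and 38.6% target, slightly above my figures, and reasoned: “The second substrate is initially all free, so it competes hard early on”.

**The run.** At 5.0 d the flask showed this: the coupling partner has run out first, with 47.1% conversion, 37.1% target and 0% of the partner left. The forecast stands; its target figure would stop fitting if the partner charge were off, since at 0.779 equiv or 1.02 equiv the target has moved by 5 points. The target took 0.412 of the partner charged, against my share of 0.411.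

**Second flask.** With 1.70 equiv of second substrate, the midpoint is 0.0504 M, the share 0.314 and the target 28.2%. The simulation of that flask gives 27.6% target at 37.6% conversion.

All constants are made up; the run is a simulation.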